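## Retrosynthetic overview

1. Target ⇐ 12‑methoxy‑11,14‑quinone (dithionite) ⇐ 11,12,14‑trimethoxy‑7‑oxo‑19,20‑olide (CAN oxidative demethylation).
2. δ‑Lactone and C‑7 ketone ⇐ 19,20‑lactol by one Cr(VI) oxidation; lactol ⇐ 4β‑CHO / 20‑OTBDPS; C‑4 methyl by α‑face methylation of the aldehyde enolate.
3. Key disconnection C‑4–C‑5 (with C‑9–C‑10): oxidative enamine (SOMO) bicyclisation of a (Z)‑polyene aldehyde, in which the aldehyde α‑carbon acts as an enolonium equivalent toward the alkene.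
4. Polyene ⇐ Z‑selective Wittig of an α‑silyloxy keto acetal (ozonolysis of silylated cyclohexenylmethanol) with an arylpropyl ylide (from 1,2,4‑trimethoxybenzene).
5. Ring order: C (bought arene) → A and B together (key step) → lactone ring.

Assumptions: 9 is bought (otherwise one DIBAL‑H reduction of methyl cyclohex‑1‑ene‑1‑carboxylate); the catalyst antipode named in step 8 is taken, by analogy with reported aryl‑terminated bicyclisations, to give the natural 5α‑H/10β series, and its enantiomer is used if the sense proves opposite; operations run in one flask count as one step.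

Conventions: positions are given in abietane numbering (C‑1 … C‑20); Ar = 2,4,5‑trimethoxy‑3‑(propan‑2‑yl)phenyl.

## Route

Step 1
Reactants: 1 1,2,4-trimethoxybenzene
Product: 4 1,2,4-trimethoxy-3-(propan-2-yl)benzene, via aryllithium 2 (not isolated), via lithium alkoxide 3 (not isolated)
Conditions: n‑BuLi, THF, 0 °C → rt; acetone, −78 → 0 °C; then THF removed, Et3SiH, TFA, CH2Cl2, 0 °C → rt
Reagents that add atoms: acetone CC(C)=O
Why: Directed ortho‑metalation occurs at C‑3 between the two flanking methoxy groups, acetone addition gives the tertiary benzylic alkoxide, and ionic hydrogenation (Et3SiH/TFA) of the derived benzylic cation leaves the isopropyl group.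

Step 2
Reactants: 4 1,2,4-trimethoxy-3-(propan-2-yl)benzene; 5 3-chloropropanoyl chloride
Product: 7 1-(3-chloropropyl)-2,4,5-trimethoxy-3-(propan-2-yl)benzene, via aryl ketone 6 (not isolated)
Conditions: TiCl4, CH2Cl2, −20 → 0 °C; then Et3SiH, 0 °C → rt
Reagents that add atoms: none
Why: Friedel–Crafts acylation goes to the free position ortho and para to two methoxy groups (future C‑8), and the titanium‑complexed electron‑rich aryl ketone is reduced in the same flask to the methylene by ionic hydrogenation, which leaves the primary chloride intact.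

Step 3
Reactants: 7 1-(3-chloropropyl)-2,4,5-trimethoxy-3-(propan-2-yl)benzene
Product: 8 triphenyl{3-[2,4,5-trimethoxy-3-(propan-2-yl)phenyl]propyl}phosphonium iodide
Conditions: PPh3, NaI, MeCN, reflux
Reagents that add atoms: triphenylphosphine c1ccc(cc1)P(c1ccccc1)c1ccccc1; sodium iodide [Na+].[I-]
Why: In situ Finkelstein exchange followed by SN2 quaternisation of triphenylphosphine gives the Wittig salt.

Step 4
Reactants: 9 (cyclohex-1-en-1-yl)methanol
Product: 10 tert-butyl[(cyclohex-1-en-1-yl)methoxy]diphenylsilane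
Conditions: TBDPSCl, imidazole, CH2Cl2, rt
Reagents that add atoms: tert-butyl(chloro)diphenylsilane CC(C)(C)[Si](Cl)(c1ccccc1)c1ccccc1
Why: Standard O‑silylation; TBDPS is chosen because it survives dilute HCl, the TFA‑buffered oxidative cyclisation and KOtBu.

Step 5
Reactants: 10 tert-butyl[(cyclohex-1-en-1-yl)methoxy]diphenylsilane
Product: 13 1-[(tert-butyldiphenylsilyl)oxy]-7,7-dimethoxyheptan-2-one, via ozonide 11 (not isolated), via keto aldehyde 12 (not isolated)
Conditions: O3, CH2Cl2, −78 °C; Me2S, −78 °C → rt; then HC(OMe)3, MeOH, PPTS (cat.), 0 °C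
Reagents that add atoms: ozone [O-][O+]=O; trimethyl orthoformate COC(OC)OC
Why: Ozonolysis with reductive work‑up opens the ring alkene to the α‑silyloxy ketone (C‑10, C‑20) and the aldehyde (C‑19), and chemoselective acetalisation masks only the unhindered aldehyde so that the ketone alone is left for olefination.

Step 6
Reactants: 8 triphenyl{3-[2,4,5-trimethoxy-3-(propan-2-yl)phenyl]propyl}phosphonium iodide; 13 1-[(tert-butyldiphenylsilyl)oxy]-7,7-dimethoxyheptan-2-one
Product: 15 tert-butyl{[(2Z)-2-(5,5-dimethoxypentyl)-5-Ar-pent-2-en-1-yl]oxy}diphenylsilane, via ylide 14 (not isolated)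
Conditions: KHMDS, THF, −78 → 0 °C; then 13, −78 °C → rt
Reagents that add atoms: none
Why: Wittig olefination of an α‑alkoxy ketone with a non‑stabilised ylide (Still‑type Z‑selective trisubstituted olefination) places the ylide‑derived chain cis to CH2OSi, giving the (Z)‑alkene whose geometry becomes the trans ring fusion in step 8.

Step 7
Reactants: 15 tert-butyl{[(2Z)-2-(5,5-dimethoxypentyl)-5-Ar-pent-2-en-1-yl]oxy}diphenylsilane
Product: 16 (6Z)-6-{[(tert-butyldiphenylsilyl)oxy]methyl}-9-Ar-non-6-enal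
Conditions: 1 M HCl, THF, rt
Reagents that add atoms: water O
Why: Acid‑catalysed acetal hydrolysis; the TBDPS ether and the trisubstituted alkene tolerate dilute acid at room temperature.

Step 8
Reactants: 16 (6Z)-6-{[(tert-butyldiphenylsilyl)oxy]methyl}-9-Ar-non-6-enal
Product: 17 (1R,4aR,10aS)-4a-{[(tert-butyldiphenylsilyl)oxy]methyl}-5,6,8-trimethoxy-7-(propan-2-yl)-1,2,3,4,4a,9,10,10a-octahydrophenanthrene-1-carbaldehyde (4α‑CHO, 5α‑H, 10β‑CH2OTBDPS)
Conditions: (2S,5S)-2-tert-butyl-3-methyl-5-(naphthalen-1-ylmethyl)imidazolidin-4-one·TFA (30 mol %), Cu(OTf)2 (2.5 equiv), NaTFA (2 equiv), TFA (3 equiv), i‑PrCN/DME, rt, slow addition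
Reagents that add atoms: none
Why: Organo‑SOMO catalysis (enantioselective oxidative polyene cyclisation): one‑electron oxidation of the catalyst‑bound enamine turns the normally nucleophilic α‑carbon C‑4 into an electrophilic radical cation (enolonium equivalent) that bonds to the nucleophilic alkene carbon C‑5, the tertiary C‑10 radical closes ring B on the free arene position ortho to OMe and Cu(II) rearomatises; the chair–chair array on the (Z)‑alkene sets C‑5 and C‑10 together (trans fusion, C‑20 axial), the imidazolidinone face‑shielding sets the absolute configuration, and C‑4 is reset in step 9.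

Step 9
Reactants: 17 tricyclic aldehyde (4α‑CHO, 4β‑H)
Product: 19 (1S,4aR,10aR)-4a-{[(tert-butyldiphenylsilyl)oxy]methyl}-5,6,8-trimethoxy-1-methyl-7-(propan-2-yl)-1,2,3,4,4a,9,10,10a-octahydrophenanthrene-1-carbaldehyde (4α‑Me, 4β‑CHO), via potassium enolate 18 (not isolated)
Conditions: KOtBu, THF/t‑BuOH, 0 °C; MeI, 0 °C → rt
Reagents that add atoms: iodomethane CI
Why: Enolate C‑alkylation of the α‑branched aldehyde: the exocyclic C‑4 enolate is methylated from the equatorial α‑face because the axial C‑10 CH2OTBDPS group blocks the β‑face (as in classical podocarpate C‑4 alkylations), which places the C‑19 carbonyl β, cis to C‑20.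

Step 10
Reactants: 19 quaternary aldehyde (4α‑Me, 4β‑CHO, 20‑OTBDPS)
Product: 21 (4S,5R,10R)-19,20-epoxy-11,12,14-trimethoxyabieta-8,11,13-trien-19-ol (lactol, both C‑19 anomers), via hydroxy aldehyde 20 (not isolated)
Conditions: TBAF, AcOH, THF, 0 °C → rt
Reagents that add atoms: none
Why: Fluoride desilylation frees the C‑20 alcohol, which is 1,3‑diaxial to the C‑19 aldehyde and closes spontaneously to the six‑membered lactol (hemiacetalisation).

Step 11
Reactants: 21 19,20‑lactol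
Product: 22 (4S,5R,10R)-11,12,14-trimethoxy-7-oxoabieta-8,11,13-trien-19,20-olide
Conditions: CrO3, AcOH/H2O, 0 °C → rt
Reagents that add atoms: chromium trioxide O=[Cr](=O)=O
Why: Chromium(VI) oxidises the lactol to the δ‑lactone and, in the same flask, the C‑7 benzylic methylene (para to the C‑12 and ortho to the C‑14 methoxy group) to the aryl ketone (benzylic oxidation), while the isopropyl methine between two ortho substituents is sterically protected.

Step 12
Reactants: 22 (4S,5R,10R)-11,12,14-trimethoxy-7-oxoabieta-8,11,13-trien-19,20-olide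
Product: 24 (4S,5R,10R)-11,14-dihydroxy-12-methoxy-7-oxoabieta-8,11,13-trien-19,20-olide (CNP0159814.2), via quinone 23 (not isolated)
Conditions: CAN, MeCN/H2O, 0 °C; then aq. Na2S2O4, EtOAc, rt, under Ar
Reagents that add atoms: water O
Why: CAN oxidative demethylation of the para‑related C‑11/C‑14 methoxy pair gives the 12‑methoxy‑1,4‑quinone, and dithionite reduction of the quinone gives the hydroquinone with no stereocentre touched.

## Compound list

1 | 1,2,4-trimethoxybenzene | COc1ccc(OC)c(OC)c1 | starting material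
2 | (2,3,6-trimethoxyphenyl)lithium | [Li]c1c(OC)ccc(OC)c1OC | intermediate
3 | lithium 2-(2,3,6-trimethoxyphenyl)propan-2-olate | [Li+].CC(C)([O-])c1c(OC)ccc(OC)c1OC | intermediate
4 | 1,2,4-trimethoxy-3-(propan-2-yl)benzene | CC(C)c1c(OC)ccc(OC)c1OC | intermediate
5 | 3-chloropropanoyl chloride | O=C(Cl)CCCl | starting material
6 | 3-chloro-1-[2,4,5-trimethoxy-3-(propan-2-yl)phenyl]propan-1-one | COc1cc(C(=O)CCCl)c(OC)c(C(C)C)c1OC | intermediate
7 | 1-(3-chloropropyl)-2,4,5-trimethoxy-3-(propan-2-yl)benzene | COc1cc(CCCCl)c(OC)c(C(C)C)c1OC | intermediate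
8 | triphenyl{3-[2,4,5-trimethoxy-3-(propan-2-yl)phenyl]propyl}phosphonium iodide | COc1cc(CCC[P+](c2ccccc2)(c2ccccc2)c2ccccc2)c(OC)c(C(C)C)c1OC.[I-] | intermediate
9 | (cyclohex-1-en-1-yl)methanol | OCC1=CCCCC1 | starting material
10 | tert-butyl[(cyclohex-1-en-1-yl)methoxy]diphenylsilane | CC(C)(C)[Si](OCC1=CCCCC1)(c1ccccc1)c1ccccc1 | intermediate
11 | 1-{[(tert-butyldiphenylsilyl)oxy]methyl}-7,8,9-trioxabicyclo[4.2.1]nonane (ozonide) | CC(C)(C)[Si](OCC12CCCCC(OO1)O2)(c1ccccc1)c1ccccc1 | intermediate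
12 | 7-[(tert-butyldiphenylsilyl)oxy]-6-oxoheptanal | O=CCCCCC(=O)CO[Si](c1ccccc1)(c1ccccc1)C(C)(C)C | intermediate
13 | 1-[(tert-butyldiphenylsilyl)oxy]-7,7-dimethoxyheptan-2-one | COC(OC)CCCCC(=O)CO[Si](c1ccccc1)(c1ccccc1)C(C)(C)C | intermediate
14 | triphenyl{3-[2,4,5-trimethoxy-3-(propan-2-yl)phenyl]propylidene}-λ5-phosphane (ylide) | COc1cc(CCC=P(c2ccccc2)(c2ccccc2)c2ccccc2)c(OC)c(C(C)C)c1OC | intermediate
15 | tert-butyl{[(2Z)-2-(5,5-dimethoxypentyl)-5-[2,4,5-trimethoxy-3-(propan-2-yl)phenyl]pent-2-en-1-yl]oxy}diphenylsilane | COC(OC)CCCC/C(CO[Si](c1ccccc1)(c1ccccc1)C(C)(C)C)=C/CCc1cc(OC)c(OC)c(C(C)C)c1OC | intermediate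
16 | (6Z)-6-{[(tert-butyldiphenylsilyl)oxy]methyl}-9-[2,4,5-trimethoxy-3-(propan-2-yl)phenyl]non-6-enal | O=CCCCC/C(CO[Si](c1ccccc1)(c1ccccc1)C(C)(C)C)=C/CCc1cc(OC)c(OC)c(C(C)C)c1OC | intermediate
17 | (1R,4aR,10aS)-4a-{[(tert-butyldiphenylsilyl)oxy]methyl}-5,6,8-trimethoxy-7-(propan-2-yl)-1,2,3,4,4a,9,10,10a-octahydrophenanthrene-1-carbaldehyde | COc1c(OC)c2c(c(OC)c1C(C)C)CC[C@@H]1[C@]2(CO[Si](c3ccccc3)(c3ccccc3)C(C)(C)C)CCC[C@H]1C=O | intermediate
18 | potassium enolate of 17 (C‑4=CH–OK) | COc1c(OC)c2c(c(OC)c1C(C)C)CC[C@@H]1[C@]2(CO[Si](c3ccccc3)(c3ccccc3)C(C)(C)C)CCCC1=C[O-].[K+] | intermediate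
19 | (1S,4aR,10aR)-4a-{[(tert-butyldiphenylsilyl)oxy]methyl}-5,6,8-trimethoxy-1-methyl-7-(propan-2-yl)-1,2,3,4,4a,9,10,10a-octahydrophenanthrene-1-carbaldehyde | COc1c(OC)c2c(c(OC)c1C(C)C)CC[C@@H]1[C@]2(CO[Si](c3ccccc3)(c3ccccc3)C(C)(C)C)CCC[C@]1(C)C=O | intermediate
20 | (1S,4aR,10aR)-4a-(hydroxymethyl)-5,6,8-trimethoxy-1-methyl-7-(propan-2-yl)-1,2,3,4,4a,9,10,10a-octahydrophenanthrene-1-carbaldehyde | COc1c(OC)c2c(c(OC)c1C(C)C)CC[C@@H]1[C@]2(CO)CCC[C@]1(C)C=O | intermediate
21 | (4S,5R,10R)-19,20-epoxy-11,12,14-trimethoxyabieta-8,11,13-trien-19-ol (lactol, C‑19 anomers) | COc1c(OC)c2c(c(OC)c1C(C)C)CC[C@@H]1[C@]23CCC[C@]1(C)C(O)OC3 | intermediate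
22 | (4S,5R,10R)-11,12,14-trimethoxy-7-oxoabieta-8,11,13-trien-19,20-olide | COc1c(OC)c2c(c(OC)c1C(C)C)C(=O)C[C@@H]1[C@]23CCC[C@]1(C)C(=O)OC3 | intermediate
23 | (4S,5R,10R)-12-methoxy-7,11,14-trioxoabieta-8,12-dien-19,20-olide (quinone) | COC1=C(C(C)C)C(=O)C2=C(C1=O)[C@]34CCC[C@](C)(C(=O)OC3)[C@@H]4CC2=O | intermediate
24 | (4S,5R,10R)-11,14-dihydroxy-12-methoxy-7-oxoabieta-8,11,13-trien-19,20-olide | COc1c(O)c2c(c(O)c1C(C)C)C(=O)C[C@@H]1[C@]23CCC[C@]1(C)C(=O)OC3 | target

## Step count and risks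

Total steps: 12. Longest linear sequence: 10 (steps 1–3 and 6–12, from 1). The side branch (steps 4–5) is 2 steps.

**Risk 1 – step 8 (oxidative bicyclisation).** Cu(II) may oxidise the trimethoxyarene in competition with the enamine. The allylic silyloxymethyl group makes the alkene less nucleophilic and crowds the chair array. The ee on this substrate is untested.

Fallback: keep the same oxidatively umpoled C‑4 but use a manganese(III) cyclisation of a chiral α‑methyl β‑keto ester, which also installs the C‑4 methyl directly. It sets out from 8 and comes back at 22. The ylide 14 from 8 is condensed (KHMDS, THF, −78 °C) with methyl 5-[(tert-butyldiphenylsilyl)oxy]-4-oxopentanoate F1 (thiazolium‑catalysed Stetter addition of (tert‑butyldiphenylsilyloxy)acetaldehyde to methyl acrylate) to give the (Z)‑alkenoate methyl (4Z)-4-{[(tert-butyldiphenylsilyl)oxy]methyl}-7-Ar-hept-4-enoate F2. Crossed Claisen condensation of F2 with the lithium enolate of (1R,2S,5R)-8-phenylmenthyl propanoate F3 (from (−)‑8‑phenylmenthol and propanoyl chloride) gives the 8‑phenylmenthyl (6Z)-6-{[(tert-butyldiphenylsilyl)oxy]methyl}-2-methyl-3-oxo-9-Ar-non-6-enoate F4. Mn(OAc)3·2H2O with Yb(OTf)3 in CF3CH2OH at −5 °C cyclises it to the 8‑phenylmenthyl 20-[(tert-butyldiphenylsilyl)oxy]-11,12,14-trimethoxy-3-oxoabieta-8,11,13-trien-19-oate F5. The ester is expected axial and cis to C‑20, as in the podocarpate precedent; the auxiliary antipode is chosen for the natural series and diastereomers are separated. The C‑3 ketone is removed through the C‑3 tosylhydrazone F6 (TsNHNH2, then catecholborane, NaOAc) to give the 8‑phenylmenthyl 20-[(tert-butyldiphenylsilyl)oxy]-11,12,14-trimethoxyabieta-8,11,13-trien-19-oate F7. TBAF/AcOH followed by TsOH in toluene at 80 °C closes the lactone to (4S,5R,10R)-11,12,14-trimethoxyabieta-8,11,13-trien-19,20-olide F8, and CrO3/AcOH oxidation of C‑7 returns to 22.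

**Risk 2 – step 11 (double chromium oxidation).** Cr(VI) may attack the electron‑rich ring (premature quinone formation) or over‑oxidise at C‑6.

Fallback: split the two oxidations and make the ketone by benzylic hydride abstraction instead of chromium C–H oxidation. It sets out from 21 and comes back at 22. DDQ in dioxane/H2O abstracts hydride from C‑7 (cation stabilised by the para C‑12 and ortho C‑14 methoxy groups); water capture and a second DDQ oxidation give the 7‑oxo lactol (4S,5R,10R)-19,20-epoxy-19-hydroxy-11,12,14-trimethoxyabieta-8,11,13-trien-7-one F9. TPAP/NMO then oxidises the lactol to the lactone, which is 22.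

**Risk 3 – step 9 (aldehyde methylation).** The hindered α‑branched aldehyde enolate may O‑methylate or react slowly.

Fallback: alkylate a metalloenamine instead of the enolate; carbon alkylation is then enforced and the α‑face preference is unchanged. It sets out from 17 and comes back at 19. Condensation of 17 with cyclohexylamine (MgSO4, CH2Cl2) gives the N‑cyclohexyl imine of 17 F10. LDA (THF, −78 → 0 °C) then MeI gives the N‑cyclohexyl imine of 19 F11, and aqueous oxalic acid hydrolysis gives 19.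

## Further compounds

F1 | step 8 | methyl 5-[(tert-butyldiphenylsilyl)oxy]-4-oxopentanoate | COC(=O)CCC(=O)CO[Si](c1ccccc1)(c1ccccc1)C(C)(C)C
F2 | step 8 | methyl (4Z)-4-{[(tert-butyldiphenylsilyl)oxy]methyl}-7-[2,4,5-trimethoxy-3-(propan-2-yl)phenyl]hept-4-enoate | COC(=O)CC/C(CO[Si](c1ccccc1)(c1ccccc1)C(C)(C)C)=C/CCc1cc(OC)c(OC)c(C(C)C)c1OC
F3 | step 8 | (1R,2S,5R)-5-methyl-2-(2-phenylpropan-2-yl)cyclohexyl propanoate | CCC(=O)O[C@@H]1C[C@H](C)CC[C@H]1C(C)(C)c1ccccc1
F4 | step 8 | (1R,2S,5R)-5-methyl-2-(2-phenylpropan-2-yl)cyclohexyl (6Z)-6-{[(tert-butyldiphenylsilyl)oxy]methyl}-2-methyl-3-oxo-9-[2,4,5-trimethoxy-3-(propan-2-yl)phenyl]non-6-enoate (C‑2 epimers) | CC(C(=O)CC/C(CO[Si](c1ccccc1)(c1ccccc1)C(C)(C)C)=C/CCc1cc(OC)c(OC)c(C(C)C)c1OC)C(=O)O[C@@H]1C[C@H](C)CC[C@H]1C(C)(C)c1ccccc1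
F5 | step 8 | 8-phenylmenthyl 20-[(tert-butyldiphenylsilyl)oxy]-11,12,14-trimethoxy-3-oxoabieta-8,11,13-trien-19-oate (4α‑Me, 5α‑H, 10β) | COc1c(OC)c2c(c(OC)c1C(C)C)CC[C@@H]1[C@]2(CO[Si](c3ccccc3)(c3ccccc3)C(C)(C)C)CCC(=O)[C@]1(C)C(=O)O[C@@H]1C[C@H](C)CC[C@H]1C(C)(C)c1ccccc1
F6 | step 8 | C‑3 tosylhydrazone of F5 | COc1c(OC)c2c(c(OC)c1C(C)C)CC[C@@H]1[C@]2(CO[Si](c3ccccc3)(c3ccccc3)C(C)(C)C)CCC(=NNS(=O)(=O)c3ccc(C)cc3)[C@]1(C)C(=O)O[C@@H]1C[C@H](C)CC[C@H]1C(C)(C)c1ccccc1
F7 | step 8 | 8-phenylmenthyl (4S,5R,10R)-20-[(tert-butyldiphenylsilyl)oxy]-11,12,14-trimethoxyabieta-8,11,13-trien-19-oate | COc1c(OC)c2c(c(OC)c1C(C)C)CC[C@@H]1[C@]2(CO[Si](c3ccccc3)(c3ccccc3)C(C)(C)C)CCC[C@]1(C)C(=O)O[C@@H]1C[C@H](C)CC[C@H]1C(C)(C)c1ccccc1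
F8 | step 8 | (4S,5R,10R)-11,12,14-trimethoxyabieta-8,11,13-trien-19,20-olide | COc1c(OC)c2c(c(OC)c1C(C)C)CC[C@@H]1[C@]23CCC[C@]1(C)C(=O)OC3
F9 | step 11 | (4S,5R,10R)-19,20-epoxy-19-hydroxy-11,12,14-trimethoxyabieta-8,11,13-trien-7-one (C‑19 anomers) | COc1c(OC)c2c(c(OC)c1C(C)C)C(=O)C[C@@H]1[C@]23CCC[C@]1(C)C(O)OC3
F10 | step 9 | N‑cyclohexyl imine of 17 | COc1c(OC)c2c(c(OC)c1C(C)C)CC[C@@H]1[C@]2(CO[Si](c3ccccc3)(c3ccccc3)C(C)(C)C)CCC[C@H]1C=NC1CCCCC1
F11 | step 9 | N‑cyclohexyl imine of 19 | COc1c(OC)c2c(c(OC)c1C(C)C)CC[C@@H]1[C@]2(CO[Si](c3ccccc3)(c3ccccc3)C(C)(C)C)CCC[C@]1(C)C=NC1CCCCC1
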